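The east run at 60 °C reads 6.0% of product at 3.00 h, and you want to know what that curve is worth for two other flasks.

| flask | substrate | coupling partner | precatalyst | temperature | remark | time |
|---|---|---|---|---|---|---|
| east | 0.023 M | 0.115 M | 0.35 mM | 60 °C | run made earlier |  |
| west | 0.023 M | 0.115 M | 0.12 mM | 60 °C | run made earlier |  |
| Tuesday's | 0.023 M | 0.115 M | 0.23 mM |  | at 60 °C until 8.0 h, from then on at 20 °C | 15 h |
| Saturday's | 0.0080 M | 0.300 M | 0.23 mM |  | at 20 °C throughout | 15 h |

| east: time / h | east: product / % | west: time / h | west: product / % |
|---|---|---|---|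
| 0.167 | 0 | 0.417 | 0 |
| 0.500 | 1.4 | 0.833 | 0 |
| 0.833 | 0.2 | 1.33 | 0.1 |
| 1.33 | 1.5 | 1.50 | 0.3 |
| 2.00 | 2.9 | 2.00 | 1.0 |
| 2.50 | 3.8 | 2.50 | 1.5 |
| 3.00 | 6.0 | 3.00 | 2.3 |

(each reading ± 0.5 percentage points)

1. the winner by amount of product, in percent of the substrate charged; "neither" if no more than 2 percentage points parts them (Tuesday's / Saturday's / neither)
2. how much product is there at the end, in percent of the substrate charged: Tuesday's
3. how much product is there at the end, in percent of the substrate charged: Saturday's

- the earlier runs do not show what temperature does; that part of a forecast is a guess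

Start with the main step by itself, turnover on a steady amount of catalyst, and treat the last stretch of east as a straight line. It gains 3.1 percentage points between 2.00 h and 3.00 h. Scaled to the [precatalyst] of 0.23 mM in Tuesday's flask, that line gives 16.3% at the change of temperature, 8.0 h.

But the runs are no lines: west reads 0% at 0.833 h, and both bend upward. So add the wait for active catalyst, taking product as rising with the square of time and with the first power of [precatalyst]. One quantity then sums up this reckoning: the ramp time, the time at which that square law reaches the whole substrate charge, so that the fraction converted is the squared ratio of time to ramp time. East, scaled to 0.23 mM, gives 15.1 h, and west, scaled likewise, gives 14.3 h.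

For Tuesday's flask the square law gives 28.0% at 8.0 h, more than the line. Next add the using up of substrate, taken as first order, and the exponential form trims this to 24.5%. Last comes the cooling, which the runs do not show. Borrowing the forecast's guess of a 20-fold slowdown, the cold hours add 1.85%, so my own figure for Tuesday's flask is 26.4%.

Saturday's flask has the same [precatalyst] but stays at 20 °C, and the runs do not test its other charges. If activation and turnover each slow 20-fold, its ramp time stretches 20-fold to 302 h, and I reckon 0.246% at 15 h.

The forecast names Tuesday's the winner, with 25% (15% to 36%) for Tuesday's flask and 1% (0% to 5%) for Saturday's: “Saturday's flask never gets warm, so both activation and turnover are slow.” Its figure for Saturday's flask stands higher than mine.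

Tuesday's flask ends at 21.4% and Saturday's at 0.158%, so Tuesday's wins.

    substrate + catalyst intermediate A → catalyst intermediate B (k = 2.90 M⁻¹ s⁻¹, Ea = 43.0 kJ mol⁻¹)
    catalyst intermediate B ⇌ catalyst intermediate C (K = 2.40, k = 0.00190 s⁻¹, Ea = 109 kJ mol⁻¹, ΔH = −72.0 kJ mol⁻¹)
    catalyst intermediate C → free catalyst + product (k = 0.450 s⁻¹, Ea = 76.0 kJ mol⁻¹)
    coupling partner + precatalyst → free catalyst + spent reagent (k = 3.50 × 10⁻⁴ M⁻¹ s⁻¹, Ea = 63.0 kJ mol⁻¹)
    coupling partner + free catalyst → catalyst intermediate A (k = 4.20 M⁻¹ s⁻¹, Ea = 49.0 kJ mol⁻¹)
    (constants at 60 °C)

Tuesday's flask held 21.3% at 8.00 h and 21.4% at 15.0 h. Read back through the same exponential law, the figure at 8.00 h gives a ramp time of 16.3 h, against the 15.1 h read from east. Saturday's flask, read the same way, gives a ramp time of 377 h, longer than 15.1 h, and left until 150 h it holds 8.71%.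

The numbers in the tables are calculated for an exercise, and the scatter is random.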